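Thursday's run ended with free monomer at 85.5% of its charge and monomer in chains at 14.4%, together 99.9%. So in that run what left one form stood in the other, and asking which form leads is asking whether the fraction f of free monomer has passed the symmetric point, half in each form.

| flask | free monomer | initiator | remark | time |
|---|---|---|---|---|
| Monday's | 0.034 M | 2.5 mM | run made earlier |  |
| Thursday's | 0.075 M | 2.5 mM | run made earlier |  |
| Sunday's | 0.050 M | 3.8 mM | run made earlier |  |
| alder | 0.050 M | 2.5 mM |  | 2.5 h |
| larch | 0.050 M | 2.5 mM |  | 8.0 h |

| run | time / h | free monomer / % | monomer in chains / % |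
|---|---|---|---|
| Monday's | 0.667 | 99.1 | 1.4 |
| Monday's | 1.33 | 97.1 | 2.6 |
| Monday's | 2.00 | 95.4 | 4.8 |
| Monday's | 2.50 | 94.4 | 5.8 |
| Monday's | 3.00 | 92.4 | 7.7 |
| Thursday's | 0.250 | 99.5 | 0.1 |
| Thursday's | 0.833 | 97.1 | 2.6 |
| Thursday's | 1.33 | 94.4 | 5.4 |
| Thursday's | 2.00 | 91.4 | 8.3 |
| Thursday's | 3.00 | 85.5 | 14.4 |
| Sunday's | 0.250 | 99.4 | 1.0 |
| Sunday's | 0.833 | 97.0 | 2.4 |
| Sunday's | 1.33 | 95.4 | 4.7 |
| Sunday's | 2.00 | 92.8 | 7.4 |
| Sunday's | 3.00 | 87.8 | 12.2 |

(standard deviation of a reading: 0.3 percentage points)

1. which of these there is most of at the end, counted by the free monomer in it, alder (free monomer / monomer in chains)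
2. which of these there is most of at the end, counted by the free monomer in it, larch (free monomer / monomer in chains)
3. how much there is at the end of the one of these that leads, in percent of the free monomer charged: alder
4. how much there is at the end of the one of these that leads, in percent of the free monomer charged: larch

- a reading or a percentage of monomer in chains counts all its forms, free or not

I turn the question round and ask what the readings would have to show for monomer in chains to lead. I take the mean pseudo-first-order slope, minus ln f over the time. At their last readings Monday's run gives 0.0263 h⁻¹ and Thursday's 0.0522 h⁻¹, and since alder and larch have the same initiator charge as these two runs and a free monomer charge between theirs, interpolating on logarithms gives me 0.0368 h⁻¹. The natural logarithm of two over that slope is 18.8 h, which I call the even-split time: the time at which a flask holding that slope reaches the symmetric point. For monomer in chains to lead in larch, the mean slope has to reach 0.0866 h⁻¹, a factor of 2.35 above mine, and in alder a factor of 7.54. Thursday's slope does climb, from 0.0353 h⁻¹ at 0.833 h to its last value, but that is a factor of 1.48. So I commit to free monomer leading in both flasks, and with the slope held I reckon 91.2% in alder and 74.5% in larch, the latter likely on the high side, since Thursday's slope climbs.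

The forecast also has free monomer leading in alder at 91.9% and free monomer in larch at 65%, lower than mine, and it says of larch: “this is an extrapolation, and the mechanism is uncertain”.

The flask gives free monomer leading in alder at 91.7% and free monomer in larch at 69.3%, so the forecast stands.

    free monomer + initiator → living end + monomer in chains (k = 4.24 L mol⁻¹ h⁻¹)
    2 initiator → spent initiator (k = 1420 L mol⁻¹ h⁻¹)
    crystals ⇌ monomer in chains, rate k3*(cs3 - [monomer in chains]) while solid is left; crystals form when [monomer in chains] > cs3 (solubility = 11.0 mM, k = 20.6 h⁻¹)
    free monomer + living end → monomer in chains + living end, rate k4*[living end]*[free monomer] (k = 225 L mol⁻¹ h⁻¹)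

Larch's mean slope to its end reads 0.0458 h⁻¹, above my 0.0368 h⁻¹ yet below the 0.0866 h⁻¹ that monomer in chains needed to lead there, and its 8.0 h stands short of the even-split time 18.8 h. The opposite outcome shows in the neighbour, the same flask as larch read at 30 h, which lies past the even-split time: in that neighbour monomer in chains leads at 80.1%, all its forms counted, with free monomer down to 19.9%.

The runs are calculated for substances that don't exist, noise included.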